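**Plan**

- Retrosynthesis: the side-chain ketone is taken back to a ring-bound alkyne (hydration), C3 of the oxolane is given back a geminal diester, and the ring is then cut at O1–C5 and C2–C3 into heptadec-2-ynal (O1=C2) and a 2-butylcyclopropane-1,1-diester (C3–C4–C5).
- Enabling feature: in the oxolane, O1–C2 is at the aldehyde oxidation level and C3–C4–C5 is a saturated three-carbon arc whose C5 carries butyl and oxygen and whose C3 is a bare CH2. The ring is therefore the formal [3+2] adduct of a C=O with a 1,3-zwitterion stored as the strained C3–C5 bond of a donor–acceptor cyclopropane (helpers: the three-membered ring and two esters on C3).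
- Forward order: chiral diol to cyclic sulfate to cyclopropane; alkyne to ynal; the [3+2] step closes the only ring; the esters are excised (saponification, double hydrodecarboxylation); the alkyne is hydrated last, so the β-alkoxy ketone never meets base.
- Stereochemistry: C5 comes from (2R)-hexane-1,2-diol through two SN2 inversions (cyclopropane closure, cyclopropane opening); C2 is set relative to C5 by the cis-selective ring closure.

Key step: step 4

Remark: the target is read as the cis-2,5-disubstituted oxolane with (2R,5R) configuration, and (2R)-hexane-1,2-diol is taken as a purchasable single enantiomer.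

**Route**

Step 1
Reactants: 1 (2R)-hexane-1,2-diol
Product: 3 (4R)-4-butyl-1,3,2-dioxathiolane 2,2-dioxide, via cyclic sulfite 2 (not isolated)
Conditions: SOCl2 (1.2 equiv), CH2Cl2, 0 °C to reflux; concentrate; then RuCl3·xH2O (0.5 mol%), NaIO4 (1.5 equiv), MeCN/H2O, 0 °C
Reagents that add atoms: thionyl chloride, O=S(Cl)Cl; sodium periodate, [Na+].[O-]I(=O)(=O)=O
Why: Cyclic sulfate formation: SOCl2 closes the diol to the cyclic sulfite, whose sulfur is then oxidised by catalytic RuO4 (from RuCl3 and NaIO4) without breaking either C–O bond, so the (R) centre is carried through untouched and both carbons become activated for displacement.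

Step 2
Reactants: 3 (4R)-4-butyl-1,3,2-dioxathiolane 2,2-dioxide; 4 dimethyl malonate
Product: 7 dimethyl (2S)-2-butylcyclopropane-1,1-dicarboxylate, via sodium dimethyl malonate 5 (not isolated), via sodium alkyl sulfate 6 (not isolated)
Conditions: NaH (2.1 equiv), DME, 0 °C to rt, then reflux
Reagents that add atoms: none
Why: Double alkylation of malonate by a cyclic sulfate: the enolate opens 3 at the primary carbon (SN2), and after a second deprotonation the malonate carbon displaces the secondary sulfate in a 3-exo-tet closure with inversion, which turns the (R) carbinol carbon into the (S) cyclopropane carbon.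

Step 3
Reactants: 8 hexadec-1-yne
Product: 11 heptadec-2-ynal, via lithium hexadec-1-yn-1-ide 9 (not isolated), via lithium hemiaminal alkoxide 10 (not isolated)
Conditions: n-BuLi (1.05 equiv), THF, −78 °C; DMF (2 equiv), −78 to 0 °C; reverse quench into cold 1 M aq. HCl/Et2O
Reagents that add atoms: N,N-dimethylformamide, CN(C)C=O
Why: Formylation of a lithium acetylide with DMF: the tetrahedral lithium hemiaminal alkoxide 10 is stable until the reverse acidic quench, which releases the ynal while keeping dimethylamine protonated so that it cannot add to the conjugated triple bond.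

Step 4
Reactants: 7 dimethyl (2S)-2-butylcyclopropane-1,1-dicarboxylate; 11 heptadec-2-ynal
Product: 13 dimethyl (2S,5R)-5-butyl-2-(hexadec-1-yn-1-yl)oxolane-3,3-dicarboxylate, via oxocarbenium malonate zwitterion 12 (not isolated)
Conditions: SnCl4 (20–50 mol%) added last to 7 and 11 (equimolar, 0.5 M in CH2Cl2), 0 to 23 °C; aq. NaHCO3 quench as soon as 7 is consumed
Reagents that add atoms: none
Why: SnCl4 chelates the geminal diester of 7 and polarises the bond between the ester-bearing carbon and the butyl-bearing carbon; the carbonyl oxygen of 11 attacks the butyl-bearing carbon from the rear in an SN2-like opening (the O1–C5 bond), which gives the tin-bound zwitterion 12, and its malonate carbon then adds to the alkynyl oxocarbenium carbon (the C2–C3 bond). The closest known reaction type is the Lewis acid catalysed formal [3+2] cycloaddition of aldehydes with donor–acceptor cyclopropane-1,1-diesters, which is known for alkyl-substituted cyclopropanes and for unsaturated aldehydes. The oxolane closes by an aldol-type 5-endo-trig attack on the C=O+ unit (enolexo with respect to the malonate), a formally strained geometry that oxocarbenium ions routinely accept. C5 is set by inversion of the (S) centre of 7, since an alkyl donor cannot support a free carbocation and the opening should stay stereospecific. C2 is set by closure through an envelope in which the butyl group and the alkynyl group of the (E)-oxocarbenium ion are both pseudo-equatorial, which gives the 2,5-cis ring. The step needs attack by the aldehyde oxygen in preference to chloride, and 1,2- in preference to 1,4-addition to the ynyl oxocarbenium ion; the concentrated equimolar solution with sub-stoichiometric SnCl4, in which little free chloride is present, and the preference for the five-membered closure over a seven-membered allene-forming one should secure both.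

Step 5
Reactants: 13 dimethyl (2S,5R)-5-butyl-2-(hexadec-1-yn-1-yl)oxolane-3,3-dicarboxylate
Product: 15 (2S,5R)-5-butyl-2-(hexadec-1-yn-1-yl)oxolane-3,3-dicarboxylic acid, via dipotassium dicarboxylate 14 (not isolated)
Conditions: KOH (10 equiv), MeOH/THF/H2O, 60 °C; then cold 1 M HCl to pH 2, extraction, concentration below 30 °C
Reagents that add atoms: potassium hydroxide, [K+].[OH-]
Why: Ester saponification: C3 is quaternary, so no enolate can form and neither retro-aldol cleavage nor β-elimination of the ring oxygen is possible, while the alkyne and both ring stereocentres are inert to aqueous hydroxide.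

Step 6
Reactants: 15 (2S,5R)-5-butyl-2-(hexadec-1-yn-1-yl)oxolane-3,3-dicarboxylic acid
Product: 17 (2R,5R)-2-butyl-5-(hexadec-1-yn-1-yl)oxolane, via monoacid 16 (not isolated)
Conditions: 9-mesityl-10-phenylacridinium tetrafluoroborate (5 mol%), PhSSPh (10 mol%), i-Pr2NEt (0.5 equiv), CF3CH2OH/CH2Cl2, 450 nm LEDs, 25 °C, N2
Reagents that add atoms: none
Why: Photoredox hydrodecarboxylation of a malonic acid: the excited acridinium oxidises the carboxylate, loss of CO2 gives the C3 radical, and hydrogen-atom transfer from PhSH (formed from PhSSPh) gives monoacid 16, which repeats the cycle, so both helper carboxyl groups leave as CO2 and C3 becomes CH2 without any ionic intermediate that could open the ring or touch C2 and C5.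

Step 7
Reactants: 17 (2R,5R)-2-butyl-5-(hexadec-1-yn-1-yl)oxolane
Product: 19 1-[(2R,5R)-5-butyloxolan-2-yl]hexadecan-2-one, via enol 18 (not isolated)
Conditions: (IPr)AuCl (2 mol%; IPr = 1,3-bis(2,6-diisopropylphenyl)imidazol-2-ylidene), AgSbF6 (2 mol%), 1,4-dioxane/H2O (4:1), 60 °C
Reagents that add atoms: water, O
Why: Gold-catalysed alkyne hydration: water adds to the alkyne π-complex of cationic monovalent gold at the carbon remote from the ring, because the electron-withdrawing C2–O bond disfavours positive charge on the adjacent alkyne carbon, and protodeauration and tautomerisation of enol 18 give the β-alkoxy ketone under acid- and base-free conditions that should not trigger retro-oxa-Michael opening, so C2 and C5 remain (R).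

**Compound list**

1 | (2R)-hexane-1,2-diol | CCCC[C@@H](O)CO | starting material
2 | (4R)-4-butyl-1,3,2-dioxathiolane 2-oxide (cyclic sulfite, both sulfur epimers) | CCCC[C@@H]1COS(=O)O1 | intermediate (not isolated)
3 | (4R)-4-butyl-1,3,2-dioxathiolane 2,2-dioxide | CCCC[C@@H]1COS(=O)(=O)O1 | intermediate
4 | dimethyl malonate | COC(=O)CC(=O)OC | starting material
5 | sodium dimethyl malonate | [Na+].COC(=O)[CH-]C(=O)OC | intermediate (not isolated)
6 | sodium (3R)-1,1-bis(methoxycarbonyl)heptan-3-yl sulfate | CCCC[C@H](CC(C(=O)OC)C(=O)OC)OS(=O)(=O)[O-].[Na+] | intermediate (not isolated)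
7 | dimethyl (2S)-2-butylcyclopropane-1,1-dicarboxylate | CCCC[C@H]1CC1(C(=O)OC)C(=O)OC | intermediate
8 | hexadec-1-yne | CCCCCCCCCCCCCCC#C | starting material
9 | lithium hexadec-1-yn-1-ide | CCCCCCCCCCCCCCC#C[Li] | intermediate (not isolated)
10 | lithium 1-(dimethylamino)heptadec-2-yn-1-olate | CCCCCCCCCCCCCCC#CC(O[Li])N(C)C | intermediate (not isolated)
11 | heptadec-2-ynal | CCCCCCCCCCCCCCC#CC=O | intermediate
12 | oxocarbenium malonate zwitterion (tin-bound in the flask, drawn without SnCl4) | CCCCCCCCCCCCCCC#CC=[O+][C@H](CCCC)CC[C-](C(=O)OC)C(=O)OC | intermediate (not isolated)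
13 | dimethyl (2S,5R)-5-butyl-2-(hexadec-1-yn-1-yl)oxolane-3,3-dicarboxylate | CCCCCCCCCCCCCCC#C[C@H]1C(C(=O)OC)(C(=O)OC)C[C@@H](CCCC)O1 | intermediate
14 | dipotassium (2S,5R)-5-butyl-2-(hexadec-1-yn-1-yl)oxolane-3,3-dicarboxylate | CCCCCCCCCCCCCCC#C[C@H]1C(C(=O)[O-])(C(=O)[O-])C[C@@H](CCCC)O1.[K+].[K+] | intermediate (not isolated)
15 | (2S,5R)-5-butyl-2-(hexadec-1-yn-1-yl)oxolane-3,3-dicarboxylic acid | CCCCCCCCCCCCCCC#C[C@H]1C(C(=O)O)(C(=O)O)C[C@@H](CCCC)O1 | intermediate
16 | (2R,5R)-5-butyl-2-(hexadec-1-yn-1-yl)oxolane-3-carboxylic acid (both C3 epimers) | CCCCCCCCCCCCCCC#C[C@H]1C(C(=O)O)C[C@@H](CCCC)O1 | intermediate (not isolated)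
17 | (2R,5R)-2-butyl-5-(hexadec-1-yn-1-yl)oxolane | CCCCCCCCCCCCCCC#C[C@H]1CC[C@@H](CCCC)O1 | intermediate
18 | 1-[(2R,5R)-5-butyloxolan-2-yl]hexadec-1-en-2-ol | CCCCCCCCCCCCCCC(O)=C[C@H]1CC[C@@H](CCCC)O1 | intermediate (not isolated)
19 | 1-[(2R,5R)-5-butyloxolan-2-yl]hexadecan-2-one | CCCCCCCCCCCCCCC(=O)C[C@H]1CC[C@@H](CCCC)O1 | target

**Count and risks**

Total steps: 7. Longest linear sequence: 6 steps (steps 1, 2, 4, 5, 6, 7); step 3 is a one-step branch.

Steps most likely to fail:

1. Step 4. The SN2 opening of an alkyl-donor cyclopropane by the weakly nucleophilic ynal oxygen may be sluggish, chloride may capture the activated cyclopropane, or partial ionisation may erode the chirality transfer and the cis preference. Fallback: the ring is built by lactone addition and oxocarbenium reduction instead. It sets out from hexadec-1-yne 8 (as its lithium salt 9), which is added at −78 °C in THF to purchased (5R)-5-butyloxolan-2-one F1 to give (5R)-5-hydroxytetracos-9-yn-8-one F2. Treatment with Et3SiH and BF3·OEt2 in CH2Cl2 at −78 to −40 °C should close F2 to the cyclic alkynyl oxocarbenium ion and deliver hydride anti to the butyl group, giving the 2,5-cis oxolane. The fallback comes back to the route at 17.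

2. Step 7. Water may attack the wrong alkyne carbon, or the Lewis acidic metal may promote retro-oxa-Michael opening and reclosure of the β-alkoxy ketone, which would scramble C2. Fallback: the oxygen is placed through silicon. It sets out from 17, which undergoes hydrosilylation with BnMe2SiH (PtCl2, XPhos, THF, 50 °C); with a propargylic oxygen substituent this should put silicon on the alkyne carbon remote from the ring and give benzyl{(E)-1-[(2R,5R)-5-butyloxolan-2-yl]hexadec-1-en-2-yl}dimethylsilane F3. Tamao–Fleming oxidation (TBAF, THF; then H2O2, KHCO3, MeOH/THF) converts the C–Si bond into the enol and hence the ketone under mild conditions. The fallback comes back at 19.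

3. Step 6. Thiyl radicals may add to the alkyne, or the sequence may stall after the first decarboxylation. Fallback: stepwise thermal and radical-chain decarboxylation. It sets out from 15, which is heated in toluene at 110 °C to lose one CO2 and give monoacid 16, now isolated. DCC coupling with N-hydroxypyridine-2-thione (DMAP cat., CH2Cl2, dark) gives the Barton ester 2-thioxopyridin-1(2H)-yl (2R,5R)-5-butyl-2-(hexadec-1-yn-1-yl)oxolane-3-carboxylate F4. Barton reductive decarboxylation (t-BuSH, visible light, toluene, rt) replaces the carboxyl group by hydrogen. The fallback comes back at 17.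

**Further compounds**

F1 | step 4 | (5R)-5-butyloxolan-2-one | O=C1CC[C@@H](CCCC)O1
F2 | step 4 | (5R)-5-hydroxytetracos-9-yn-8-one | CCCCCCCCCCCCCCC#CC(=O)CC[C@H](O)CCCC
F3 | step 7 | benzyl{(E)-1-[(2R,5R)-5-butyloxolan-2-yl]hexadec-1-en-2-yl}dimethylsilane | CCCCCCCCCCCCCC/C(=C\[C@H]1CC[C@@H](CCCC)O1)[Si](C)(C)Cc1ccccc1
F4 | step 6 | 2-thioxopyridin-1(2H)-yl (2R,5R)-5-butyl-2-(hexadec-1-yn-1-yl)oxolane-3-carboxylate (both C3 epimers) | CCCCCCCCCCCCCCC#C[C@H]1C(C(=O)ON2C=CC=CC2=S)C[C@@H](CCCC)O1
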